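Late in a run the two products, mirror images joined by a candidate step, may drift towards equal amounts. So I took an excess E of left-handed over right-handed product as belonging to a moment, not to a recipe.

| setting | noon | dusk | west | east |
|---|---|---|---|---|
| left-handed substrate | 0.13 M | 0.30 M | 0.20 M | 0.20 M |
| right-handed substrate | 0.13 M | 0.30 M | 0.20 M | 0.20 M |
| coupling partner | 2.2 equiv | 2.2 equiv | 2.20 equiv | 2.20 equiv |
| precatalyst | 0.5 mol% | 0.5 mol% | 0.5 mol% | 0.5 mol% |
| temperature | −6 °C | 2 °C | −10 °C | 5 °C |
| remark | run made earlier | run made earlier |  |  |
| time |  |  | 20 min | 20 min |

- noon (time / min: left-handed product / %, right-handed product / %, left-handed substrate / %): 1.33: 1, 0, 53; 2.00: 0, 0, 48; 4.00: 5, 1, 46; 6.00: 8, 3, 42; 10.0: 8, 8, 43; 15.0: 13, 4, 37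
- dusk (time / min: left-handed product / %, right-handed product / %, left-handed substrate / %): 0.667: 8, 3, 46; 1.00: 7, 2, 43; 2.00: 9, 3, 39; 3.00: 11, 9, 39; 6.00: 16, 14, 32; 8.00: 18, 12, 30

(readings scatter by 2 percentage points)

- coupling partner is single-handed; left-handed substrate and right-handed substrate are mirror images of each other, charged as a racemate, each of them at the stated concentration
- the numbers in the tables scatter by 2 percentage points (one standard deviation)
- candidate steps: coupling partner + right-handed substrate -> right-handed product; left-handed product <-> right-handed product; left-handed substrate + racemization catalyst <-> right-handed substrate + racemization catalyst; 2 coupling partner -> self-condensation product; coupling partner + precatalyst -> racemization catalyst + spent reagent; coupling partner + left-handed substrate -> left-handed product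
- an excess is the difference of the two amounts in percent of their sum
- an excess is below zero if the other one leads
- the handed part of coupling partner does not stay in what it makes, so the products of the two hands are mirror images too

* the flask that comes out highest in excess of left-handed product over right-handed product, or "all alike" when all lie within 1.5 percentage points (west / east / all alike)
* excess of left-handed product over right-handed product at the end, west
* excess of left-handed product over right-handed product at the end, east

The bench rule of thumb takes E read off a run as a constant of the recipe and carries it to the next flask. I pooled the last 3 readings of each run against the scatter. Noon gave E = 31.8% at a mean conversion c (both products together) of 14.7%. Dusk gave 12.5% at 26.7%. The rule stopped there: the conversion in dusk stood at 1.82 times that in noon, while E stood at 0.393 of its noon value. So I carried 1.61 as the price g, the points of excess lost per point of conversion. The two runs differ in temperature as well as concentration, so g is a rough reading across both changes; it puts E at zero at c = 34.4%.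

In the noon run, conversion grew from 11.0% to 17.0% between 6.00 min and 15.0 min, roughly as the root of time. I therefore scaled c by the root of concentration times time, leaving aside the temperature, −10 °C in west against −6 °C in noon and 5 °C in east against 2 °C in dusk. From noon's last reading, I reckoned west at c = 24.3%, and the price then gave E = 16.2%. From dusk's last reading, I reckoned east at c = 38.7%, beyond the zero of the line, so I expected little excess there.

The forecast, higher than my west, named west, with 30% (18% to 43%) for west and 10% (1% to 22%) for east, since “East is warm and runs to a time equivalent to past the dusk endpoint”.

The flasks give 25.0% in west and 6.97% in east, so west leads.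

    coupling partner + right-handed substrate → right-handed product (k = 0.150 M⁻¹ min⁻¹, Ea = 63.0 kJ mol⁻¹)
    left-handed product ⇌ right-handed product (k = 0.0370 min⁻¹, Ea = 90.0 kJ mol⁻¹)
    left-handed substrate + racemization catalyst ⇌ right-handed substrate + racemization catalyst, rate k3*[racemization catalyst]*[left-handed substrate] forward; the back reaction follows from the equilibrium constant (k = 130 M⁻¹ min⁻¹, Ea = 44.0 kJ mol⁻¹)
    2 coupling partner → self-condensation product (k = 0.240 M⁻¹ min⁻¹, Ea = 49.0 kJ mol⁻¹)
    coupling partner + precatalyst → racemization catalyst + spent reagent (k = 0.0390 M⁻¹ min⁻¹, Ea = 75.0 kJ mol⁻¹)
    coupling partner + left-handed substrate → left-handed product (k = 0.250 M⁻¹ min⁻¹, Ea = 58.0 kJ mol⁻¹)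
    (constants at 5 °C)

Neither flask had come to rest at 20 min. At the conversion of 20.6% in west, the price g gives 22.3%, and the flask shows 25.0%. The relaxation half-life of the products in west, by the step joining them alone and both ways together, is 86.1 min, long against the time. After 200 min, west stands at conversion 41.1%, past the line's zero, with 1.72% of its coupling partner left, yet it still shows 6.88%. East, with left-handed product 24.2% and right-handed product 24.2% after 200 min, shows 0%.

(The runs are simulated for substances that don't exist.)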